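**Plan**
- Retrosynthesis: the pyran is opened at C1–O2–C3 to a masked formyl group on C8a and a C3≡C4 alkyne on C4a. The carbocycle is then cut at C6–C7 and at C4a–C8a, which leaves an acyclic keto ester whose diynoyl unit (C3 to C6) is parked as an aryl ester on the orsellinate 2‑OH.
- Enabling feature: C7 (quaternary, bearing Me and the orsellinate oxygen) lies between the C6 and C8 ketones, and C4a is β to C6=O and bonded to C8a, which is α to C8=O. Ring C4a–C5–C6–C7–C8–C8a is therefore a Claisen‑plus‑Michael [3+3] retron, and the orsellinate 2‑OH can hand the acyl group to C7.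
- Forward: a diynoic acid and a keto‑acetal orsellinate are made separately and joined by an aryl ester bond. One base‑triggered domino (O‑to‑C acyl transfer, then 6‑endo Michael) builds the carbocycle. Unmasking of C1 and CuI‑catalysed 6‑endo closure then form the pyran, and acid frees the enal and the 4‑OH.
- Stereochemistry: the only stereocentre, C7 (R), is created in the acyl transfer of the key step under a chiral ammonium counter‑ion. The E alkene comes unchanged from the starting enynol.

Key step: step 9

Remark: the E enynol and the (1,3‑dioxolan‑2‑ylmethyl)magnesium bromide solution are taken as catalogue items.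

**Step 1**
Reactants: 1 (2E)-pent-2-en-4-yn-1-ol; 2 ethylene glycol
Product: 4 2-[(1E)-but-1-en-3-yn-1-yl]-1,3-dioxolane, via enynal 3 (not isolated)
Conditions: MnO2 (10 equiv), CH2Cl2, rt; filter; then ethylene glycol, PPTS (5 mol %), MgSO4, CH2Cl2, rt
Reagents that add atoms: ethylene glycol (2), OCCO
Why: MnO2 oxidizes the allylic alcohol without touching the alkyne or the E geometry, and the volatile enynal is trapped at once by acid‑catalysed acetalization, so the aldehyde travels masked through all basic steps.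

**Step 2**
Reactants: 4 2-[(1E)-but-1-en-3-yn-1-yl]-1,3-dioxolane; 5 N-bromosuccinimide
Product: 6 2-[(1E)-4-bromobut-1-en-3-yn-1-yl]-1,3-dioxolane
Conditions: NBS, AgNO3 (10 mol %), acetone, rt, dark
Reagents that add atoms: N-bromosuccinimide (5), O=C1CCC(=O)N1Br
Why: Silver‑catalysed electrophilic bromination of a terminal alkyne C–H is specific for the acetylenic position and is neutral, so the alkene and the acetal should survive.

**Step 3**
Reactants: 6 2-[(1E)-4-bromobut-1-en-3-yn-1-yl]-1,3-dioxolane; 7 prop-2-ynoic acid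
Product: 8 (6E)-7-(1,3-dioxolan-2-yl)hept-6-ene-2,4-diynoic acid
Conditions: CuCl (5 mol %), NH2OH·HCl (10 mol %), n-BuNH2 (30% aq), MeOH, 0 °C; then citric acid to pH 4, 0 °C
Reagents that add atoms: prop-2-ynoic acid (7), C#CC(=O)O
Why: Cadiot–Chodkiewicz coupling of a 1‑bromoalkyne with propiolic acid (present as its ammonium carboxylate) is the classical entry to alka‑2,4‑diynoic acids, and the basic medium protects the acetal.

**Step 4**
Reactants: 9 2-chloropropanoyl chloride; 10 N,O-dimethylhydroxylamine hydrochloride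
Product: 11 2-chloro-N-methoxy-N-methylpropanamide (racemic)
Conditions: Et3N (2.2 equiv), CH2Cl2, 0 °C
Reagents that add atoms: N,O-dimethylhydroxylamine hydrochloride (10), CNOC.Cl
Why: Acylation of the hydroxylamine by the acid chloride gives the Weinreb amide, the secondary chloride being inert at 0 °C.

**Step 5**
Reactants: 11 2-chloro-N-methoxy-N-methylpropanamide; 12 (1,3-dioxolan-2-ylmethyl)magnesium bromide
Product: 13 3-chloro-1-(1,3-dioxolan-2-yl)butan-2-one (racemic)
Conditions: THF, 0 °C to rt; sat. aq NH4Cl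
Reagents that add atoms: (1,3-dioxolan-2-ylmethyl)magnesium bromide (12), Br[Mg]CC1OCCO1
Why: Weinreb ketone synthesis: the Grignard reagent adds once to give a magnesium chelate that releases the ketone only on work‑up, and α‑chloro Weinreb amides are an accepted substrate class for it.

**Step 6**
Reactants: 14 orsellinic acid (2,4-dihydroxy-6-methylbenzoic acid); 13 3-chloro-1-(1,3-dioxolan-2-yl)butan-2-one
Product: 15 4-(1,3-dioxolan-2-yl)-3-oxobutan-2-yl 2,4-dihydroxy-6-methylbenzoate (racemic)
Conditions: KHCO3 (1.1 equiv), NaI (10 mol %), DMF, 40 °C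
Reagents that add atoms: 3-chloro-1-(1,3-dioxolan-2-yl)butan-2-one (13), CC(Cl)C(=O)CC1OCCO1
Why: Only the carboxylate is ionized by KHCO3 and it displaces the α‑keto chloride after Finkelstein exchange (SN2 O‑alkylation, the method of choice for a 2,6‑disubstituted benzoic acid); the new CH(O) centre is racemic, which is harmless because it is planarized in step 9.

**Step 7**
Reactants: 15 4-(1,3-dioxolan-2-yl)-3-oxobutan-2-yl 2,4-dihydroxy-6-methylbenzoate; 16 chloromethyl methyl ether
Product: 17 4-(1,3-dioxolan-2-yl)-3-oxobutan-2-yl 2-hydroxy-4-(methoxymethoxy)-6-methylbenzoate (racemic)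
Conditions: MOMCl (1.05 equiv), i-Pr2NEt, CH2Cl2, 0 °C
Reagents that add atoms: chloromethyl methyl ether (16), COCCl
Why: The 2‑hydroxyl is locked in a hydrogen bond to the ester carbonyl, so Williamson‑type alkylation should take place only at the free, more acidic 4‑hydroxyl.

**Step 8**
Reactants: 17 4-(1,3-dioxolan-2-yl)-3-oxobutan-2-yl 2-hydroxy-4-(methoxymethoxy)-6-methylbenzoate; 8 (6E)-7-(1,3-dioxolan-2-yl)hept-6-ene-2,4-diynoic acid
Product: 18 4-(1,3-dioxolan-2-yl)-3-oxobutan-2-yl 2-{[(6E)-7-(1,3-dioxolan-2-yl)hept-6-ene-2,4-diynoyl]oxy}-4-(methoxymethoxy)-6-methylbenzoate (racemic)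
Conditions: DCC (1.1 equiv), DMAP (5 mol %), CH2Cl2, −10 °C
Reagents that add atoms: (6E)-7-(1,3-dioxolan-2-yl)hept-6-ene-2,4-diynoic acid (8), OC(=O)C#CC#C/C=C/C1OCCO1
Why: Steglich esterification acylates the remaining chelated phenol under anhydrous, near‑neutral conditions that spare both acetals, and the aryl ester so formed is at once the tether and the activating group for step 9.

**Step 9**
Reactants: 18 4-(1,3-dioxolan-2-yl)-3-oxobutan-2-yl 2-{[(6E)-7-(1,3-dioxolan-2-yl)hept-6-ene-2,4-diynoyl]oxy}-4-(methoxymethoxy)-6-methylbenzoate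
Product: 20 (1R)-4-[(3E)-4-(1,3-dioxolan-2-yl)but-3-en-1-yn-1-yl]-5-(1,3-dioxolan-2-yl)-1-methyl-2,6-dioxocyclohex-3-en-1-yl 2-hydroxy-4-(methoxymethoxy)-6-methylbenzoate, via acyclic triketone 19 (not isolated)
Conditions: N-(9-anthracenylmethyl)-O-allylcinchonidinium or -cinchoninium bromide (10 mol %, the one pseudoenantiomer that leads to (1R)-20), Cs2CO3 (powdered, 3 equiv), toluene/CH2Cl2 (4:1), −20 to 0 °C; AcOH quench
Reagents that add atoms: none
Why: Proposed new method: the ammonium enolate of C7 (the most acidic C–H, being α to the C8 ketone and to the acyloxy oxygen) attacks the aryl ester carbonyl through a seven‑membered transition state, so that the diynoyl group moves from the phenol oxygen to C7 (bond C6–C7) and the 2‑hydroxyl is freed as phenoxide, after which the C8a enolate of the new non‑enolizable 1,3‑diketone adds to the ynone β‑carbon C4a (bond C4a–C8a) and the product rests as its stabilized vinylogous‑acid anion, the whole being an isomerization. The closest known reaction types are the Baker–Venkataraman O‑to‑C acyl shift, the intramolecular C‑acylation of ketone enolates by aryl esters directed by a chiral ammonium counter‑ion (which gives quaternary 1,3‑diketones), and the Michael cyclization of ketone enolates onto ynones. The carbocycle closes in the 6‑endo‑dig mode by attack of carbon, whereas attack of the enolate oxygen would give a non‑aromatic pyranone lacking the vinylogous‑acid stabilization. C7 is the only lasting new stereocentre (C8a is enolizable and becomes sp2 in step 10) and is set in the acyl transfer by the cinchona ammonium cation, which pairs with the enolate oxygen and shields one enolate face from the tethered acyl group; the sense of induction cannot be predicted, and the choice between the two pseudoenantiomeric salts is made by a test reaction. The step needs 1,2‑attack at the ester carbonyl instead of conjugate addition to the diyne, no attack on the orsellinate carbonyl and no free alkoxide: the tether turns the conjugate mode into a nine‑membered closure, the orsellinate carbonyl is shielded by its two ortho substituents, and the cyclic acetal at C1 cannot expel a free alkoxide. The racemic background path should stay low because Cs2CO3 is insoluble and the enolate enters the solution only as the ammonium ion pair.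

**Step 10**
Reactants: 20 (1R)-4-[(3E)-4-(1,3-dioxolan-2-yl)but-3-en-1-yn-1-yl]-5-(1,3-dioxolan-2-yl)-1-methyl-2,6-dioxocyclohex-3-en-1-yl 2-hydroxy-4-(methoxymethoxy)-6-methylbenzoate
Product: 22 (7R)-3-[(E)-2-(1,3-dioxolan-2-yl)ethenyl]-7-methyl-6,8-dioxo-7,8-dihydro-6H-isochromen-7-yl 2-hydroxy-4-(methoxymethoxy)-6-methylbenzoate, via formyl vinylogous acid 21 (not isolated)
Conditions: PPTS (20 mol %), acetone/H2O (10:1), rt; then CuI (10 mol %), i-Pr2NEt (0.5 equiv), CH2Cl2, rt
Reagents that add atoms: water, O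
Why: The C1 acetal sits on the α‑carbon of an enolized vinylogous acid, so its ionization is enol‑assisted and mild acid should unmask it selectively beside the side‑chain acetal and the MOM ether; the resulting 2‑formyl‑3‑alkynyl vinylogous acid then undergoes the CuI‑catalysed 6‑endo‑dig cycloisomerization through the formyl oxygen that is established for azaphilone formation from this substitution pattern, and C7 is not touched.

**Step 11**
Reactants: 22 (7R)-3-[(E)-2-(1,3-dioxolan-2-yl)ethenyl]-7-methyl-6,8-dioxo-7,8-dihydro-6H-isochromen-7-yl 2-hydroxy-4-(methoxymethoxy)-6-methylbenzoate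
Product: 23 (7R)-7-methyl-6,8-dioxo-3-[(1E)-3-oxoprop-1-en-1-yl]-7,8-dihydro-6H-isochromen-7-yl 2,4-dihydroxy-6-methylbenzoate
Conditions: 3 M aq HCl/THF (1:3), rt to 40 °C
Reagents that add atoms: water, O
Why: Aqueous acid hydrolyses the vinyl dioxolane to the E enal and cleaves the aryl MOM ether, while the azaphilone core and the tertiary ester (whose ionization is disfavoured by the two flanking carbonyls) should be acid‑stable, and the quaternary C7 cannot epimerize.

**Compound list**
1 | (2E)-pent-2-en-4-yn-1-ol | OC/C=C/C#C | starting material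
2 | ethylene glycol | OCCO | starting material
3 | (2E)-pent-2-en-4-ynal (enynal, formed in the flask) | O=C/C=C/C#C | intermediate
4 | 2-[(1E)-but-1-en-3-yn-1-yl]-1,3-dioxolane | C#C/C=C/C1OCCO1 | intermediate
5 | N-bromosuccinimide | O=C1CCC(=O)N1Br | starting material
6 | 2-[(1E)-4-bromobut-1-en-3-yn-1-yl]-1,3-dioxolane | BrC#C/C=C/C1OCCO1 | intermediate
7 | prop-2-ynoic acid | C#CC(=O)O | starting material
8 | (6E)-7-(1,3-dioxolan-2-yl)hept-6-ene-2,4-diynoic acid | OC(=O)C#CC#C/C=C/C1OCCO1 | intermediate
9 | 2-chloropropanoyl chloride (racemic) | CC(Cl)C(=O)Cl | starting material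
10 | N,O-dimethylhydroxylamine hydrochloride | CNOC.Cl | starting material
11 | 2-chloro-N-methoxy-N-methylpropanamide (racemic) | CC(Cl)C(=O)N(C)OC | intermediate
12 | (1,3-dioxolan-2-ylmethyl)magnesium bromide | Br[Mg]CC1OCCO1 | starting material
13 | 3-chloro-1-(1,3-dioxolan-2-yl)butan-2-one (racemic) | CC(Cl)C(=O)CC1OCCO1 | intermediate
14 | orsellinic acid (2,4-dihydroxy-6-methylbenzoic acid) | Cc1cc(O)cc(O)c1C(=O)O | starting material
15 | 4-(1,3-dioxolan-2-yl)-3-oxobutan-2-yl 2,4-dihydroxy-6-methylbenzoate (racemic) | CC(OC(=O)c1c(C)cc(O)cc1O)C(=O)CC1OCCO1 | intermediate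
16 | chloromethyl methyl ether | COCCl | starting material
17 | 4-(1,3-dioxolan-2-yl)-3-oxobutan-2-yl 2-hydroxy-4-(methoxymethoxy)-6-methylbenzoate (racemic) | CC(OC(=O)c1c(C)cc(OCOC)cc1O)C(=O)CC1OCCO1 | intermediate
18 | 4-(1,3-dioxolan-2-yl)-3-oxobutan-2-yl 2-{[(6E)-7-(1,3-dioxolan-2-yl)hept-6-ene-2,4-diynoyl]oxy}-4-(methoxymethoxy)-6-methylbenzoate (racemic at the CH–O carbon) | CC(OC(=O)c1c(C)cc(OCOC)cc1OC(=O)C#CC#C/C=C/C1OCCO1)C(=O)CC1OCCO1 | intermediate
19 | (3S,9E)-1,10-bis(1,3-dioxolan-2-yl)-3-methyl-2,4-dioxodec-9-ene-5,7-diyn-3-yl 2-hydroxy-4-(methoxymethoxy)-6-methylbenzoate (acyclic triketone, formed in the flask; same spatial arrangement at the quaternary carbon as in 20) | COCOc1cc(C)c(C(=O)O[C@](C)(C(=O)C#CC#C/C=C/C2OCCO2)C(=O)CC2OCCO2)c(O)c1 | intermediate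
20 | (1R)-4-[(3E)-4-(1,3-dioxolan-2-yl)but-3-en-1-yn-1-yl]-5-(1,3-dioxolan-2-yl)-1-methyl-2,6-dioxocyclohex-3-en-1-yl 2-hydroxy-4-(methoxymethoxy)-6-methylbenzoate (ring C5 enolizable, not assigned) | COCOc1cc(C)c(C(=O)O[C@]2(C)C(=O)C=C(C#C/C=C/C3OCCO3)C(C3OCCO3)C2=O)c(O)c1 | intermediate
21 | (1R)-4-[(3E)-4-(1,3-dioxolan-2-yl)but-3-en-1-yn-1-yl]-5-(hydroxymethylidene)-1-methyl-2,6-dioxocyclohex-3-en-1-yl 2-hydroxy-4-(methoxymethoxy)-6-methylbenzoate (formyl vinylogous acid, formed in the flask) | COCOc1cc(C)c(C(=O)O[C@]2(C)C(=O)C=C(C#C/C=C/C3OCCO3)C(=CO)C2=O)c(O)c1 | intermediate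
22 | (7R)-3-[(E)-2-(1,3-dioxolan-2-yl)ethenyl]-7-methyl-6,8-dioxo-7,8-dihydro-6H-isochromen-7-yl 2-hydroxy-4-(methoxymethoxy)-6-methylbenzoate | COCOc1cc(C)c(C(=O)O[C@]2(C)C(=O)C=C3C=C(/C=C/C4OCCO4)OC=C3C2=O)c(O)c1 | intermediate
23 | (7R)-7-methyl-6,8-dioxo-3-[(1E)-3-oxoprop-1-en-1-yl]-7,8-dihydro-6H-isochromen-7-yl 2,4-dihydroxy-6-methylbenzoate | Cc1cc(O)cc(O)c1C(=O)O[C@]1(C)C(=O)C=C2C=C(/C=C/C=O)OC=C2C1=O | target

**Step count:** 11 steps in total. **Longest linear sequence:** 8 steps (steps 4, 5, 6, 7, 8, 9, 10, 11).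

**Steps most likely to fail**

Step 9 (bears the label). What may go wrong:
- enolization under the mild heterogeneous base may be too slow, so that cleavage of the aryl ester or addition to the diyne takes over;
- facial selectivity in the acyl transfer may be poor;
- the ring may close through the enolate oxygen instead of carbon.

The fallback uses known chemistry, sets out from 4 and 14, and comes back at 22. Sonogashira coupling of 4 with 6-bromo-2,4-dihydroxy-3-methylbenzaldehyde F1 (PdCl2(PPh3)2, CuI, Et3N, DMF) would give 6-[(3E)-4-(1,3-dioxolan-2-yl)but-3-en-1-yn-1-yl]-2,4-dihydroxy-3-methylbenzaldehyde F2. Copper–sparteine–dioxygen oxidative dearomatization ([Cu(MeCN)4]PF6, the sparteine enantiomer that delivers the R carbinol, O2, −78 °C) followed by CuI‑catalysed cycloisomerization would give the tertiary alcohol (7R)-3-[(E)-2-(1,3-dioxolan-2-yl)ethenyl]-7-hydroxy-7-methyl-6H-isochromene-6,8(7H)-dione F3. In parallel, 14 would be converted with acetone, (CF3CO)2O and CF3CO2H into 7-hydroxy-2,2,5-trimethyl-4H-1,3-benzodioxin-4-one F4, and then with MOMCl and i-Pr2NEt into 7-(methoxymethoxy)-2,2,5-trimethyl-4H-1,3-benzodioxin-4-one F5. The sodium alkoxide of F3 (NaN(SiMe3)2, THF, −78 °C) would open F5 with loss of acetone (the established alkoxide opening of such benzodioxinones to salicylate esters) to give 22.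

Step 8. What may go wrong: DMAP or the phenol may add in conjugate fashion to the activated diynoic acid, and acylation of the chelated, hindered phenol may be slow. The fallback sets out from 17 and 6 and comes back at 18. Ester 17 would be acylated (DCC, catalytic DMAP) with commercial, less electrophilic 3-(trimethylsilyl)prop-2-ynoic acid to give 4-(1,3-dioxolan-2-yl)-3-oxobutan-2-yl 4-(methoxymethoxy)-6-methyl-2-{[3-(trimethylsilyl)prop-2-ynoyl]oxy}benzoate F6. Copper‑mediated coupling of this alkynylsilane with bromoalkyne 6 (CuCl, DMF, 60 °C) would then build the diyne on the ester and give 18.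

Step 3. What may go wrong: copper may promote decarboxylation of the 2‑alkynoic acid, the bromoalkyne may homocouple, and the acetal may be lost during acidification. The fallback sets out from 6 and comes back at 8. Cadiot–Chodkiewicz coupling of 6 with ethynyltriisopropylsilane (CuCl, NH2OH·HCl, n-BuNH2) would give triisopropyl[(5E)-6-(1,3-dioxolan-2-yl)hexa-5-ene-1,3-diyn-1-yl]silane F7. Bu4NF (THF, 0 °C) would give 2-[(1E)-hexa-1-ene-3,5-diyn-1-yl]-1,3-dioxolane F8, used at once in solution. Deprotonation with n-BuLi (THF, −78 °C) and trapping with CO2, with acidification only to pH 4, would give 8.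

**Further compounds**
F1 | step 9 | 6-bromo-2,4-dihydroxy-3-methylbenzaldehyde | O=Cc1c(Br)cc(O)c(C)c1O
F2 | step 9 | 6-[(3E)-4-(1,3-dioxolan-2-yl)but-3-en-1-yn-1-yl]-2,4-dihydroxy-3-methylbenzaldehyde | O=Cc1c(C#C/C=C/C2OCCO2)cc(O)c(C)c1O
F3 | step 9 | (7R)-3-[(E)-2-(1,3-dioxolan-2-yl)ethenyl]-7-hydroxy-7-methyl-6H-isochromene-6,8(7H)-dione | O[C@]1(C)C(=O)C=C2C=C(/C=C/C3OCCO3)OC=C2C1=O
F4 | step 9 | 7-hydroxy-2,2,5-trimethyl-4H-1,3-benzodioxin-4-one | Cc1cc(O)cc2OC(C)(C)OC(=O)c12
F5 | step 9 | 7-(methoxymethoxy)-2,2,5-trimethyl-4H-1,3-benzodioxin-4-one | COCOc1cc(C)c2C(=O)OC(C)(C)Oc2c1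
F6 | step 8 | 4-(1,3-dioxolan-2-yl)-3-oxobutan-2-yl 4-(methoxymethoxy)-6-methyl-2-{[3-(trimethylsilyl)prop-2-ynoyl]oxy}benzoate | CC(OC(=O)c1c(C)cc(OCOC)cc1OC(=O)C#C[Si](C)(C)C)C(=O)CC1OCCO1
F7 | step 3 | triisopropyl[(5E)-6-(1,3-dioxolan-2-yl)hexa-5-ene-1,3-diyn-1-yl]silane | CC(C)[Si](C#CC#C/C=C/C1OCCO1)(C(C)C)C(C)C
F8 | step 3 | 2-[(1E)-hexa-1-ene-3,5-diyn-1-yl]-1,3-dioxolane | C#CC#C/C=C/C1OCCO1
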